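**Strategy.** The target is ent-epifisetinidol-(4α→6)-fisetinidol. Both flavan units are traced to one achiral 2-aryl-4H-chromene whose ring C is closed across C2–C3. In the precursor, an aryl ester, C2 is the ester carbonyl carbon, already bonded to O1 and to ring B, and C3 is the inner carbon of an ortho-allyl group on ring A. A titanium-alkylidene carbonyl–olefin metathesis cascade joins them as the C2=C3 enol ether in one operation. It exploits the O1–C2(aryl)–C3(OH) array of ring C, the anti-Markovnikov hydrate of that enol ether: enantiodivergent hydroboration then gives both antipodes of the 2,3-trans alcohol, one used as lower unit, the other inverted at C3, activated at C4 and coupled to C6.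

Key step: step 4

Remark: flavan numbering is used (O1, C2, C3, C4, C4a, C5–C8, C8a; ring A = benzo ring, ring B = 2-aryl ring, ring C = pyran ring); Bn = benzyl, Ipc = isopinocampheyl.

Assumption: the facial sense of IpcBH2 on chromene 8 is taken to follow that known for 1-arylcycloalkenes; if it proves opposite, the two reagent antipodes are simply exchanged between step 5 and step 6, since both antipodes of the alcohol are needed.

**Step 1**
Reactants: 1 3-(benzyloxy)phenol; 2 allyl bromide
Product: 3 1-(allyloxy)-3-(benzyloxy)benzene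
Conditions: K2CO3, acetone, reflux
Reagents that add atoms: none
Why: Williamson ether synthesis, SN2 attack of the phenoxide on the allylic bromide, with the benzyl ether untouched.

**Step 2**
Reactants: 3 1-(allyloxy)-3-(benzyloxy)benzene
Product: 4 2-allyl-5-(benzyloxy)phenol
Conditions: N,N-diethylaniline, 195 °C, argon
Reagents that add atoms: none
Why: aromatic Claisen rearrangement ([3,3]-sigmatropic shift, then tautomerisation); migration to the unhindered ortho position para to the benzyloxy group should be favoured, and the minor 2-allyl-3-(benzyloxy)phenol is removed by chromatography.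

**Step 3**
Reactants: 4 2-allyl-5-(benzyloxy)phenol; 5 3,4-bis(benzyloxy)benzoic acid
Product: 6 2-allyl-5-(benzyloxy)phenyl 3,4-bis(benzyloxy)benzoate
Conditions: DCC, DMAP (cat.), CH2Cl2, 0 °C to rt
Reagents that add atoms: none
Why: Steglich esterification through the O-acylisourea and acylpyridinium, which acylates the phenol cleanly and puts O1, the future C2 and ring B in place.

**Step 4**
Reactants: 6 2-allyl-5-(benzyloxy)phenyl 3,4-bis(benzyloxy)benzoate
Product: 8 7-(benzyloxy)-2-[3,4-bis(benzyloxy)phenyl]-4H-chromene, via acyclic enol ether 7 (not isolated)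
Conditions: Tebbe reagent Cp2Ti(μ-Cl)(μ-CH2)AlMe2 (4 equiv), pyridine (cat.), THF, 25 °C then reflux; aqueous NaOH work-up, basic alumina
Reagents that add atoms: none
Why: Cp2Ti=CH2 released from the Tebbe reagent first methylenates the aryl ester carbonyl through an oxatitanacyclobutane to give the 1,1-disubstituted enol ether 7; a second equivalent adds to the terminal allyl olefin, the titanacyclobutane loses ethylene to leave a titanium alkylidene on C3, and this closes onto the enol ether by [2+2] cycloaddition and cycloreversion, which forms C2=C3 and returns Cp2Ti=CH2. The closest known reaction type is the titanium-alkylidene olefinic ester cyclisation (tandem carbonyl methylenation and ring-closing olefin metathesis) that turns olefinic esters into six-membered cyclic enol ethers. Ring C is closed as a six-membered ring by ring-closing metathesis between the alkylidene carbon C3 and the enol ether carbon C2, the substrate already holding O1, C8a, C4a and C4 of that ring. No stereocentre is formed: C2 and C3 become the two sp2 carbons on which step 5 and step 6 later set both centres. The step needs cyclisation to win over simple methylenation and must not shift the allyl double bond into conjugation (which would lead to a benzofuran); the ortho placement of ester and allyl group on ring A, the strain-free six-membered product and the conjugation of the new enol ether with ring B should secure this, and the benzyl ethers are inert to the reagent.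

**Step 5**
Reactants: 8 7-(benzyloxy)-2-[3,4-bis(benzyloxy)phenyl]-4H-chromene
Product: 10 (2R,3S)-7-(benzyloxy)-2-[3,4-bis(benzyloxy)phenyl]chroman-3-ol, via alkylborane 9 (not isolated)
Conditions: IpcBH2 [from (+)-α-pinene], Et2O/THF, −25 °C; then NaOH, H2O2, 0 °C to rt
Reagents that add atoms: hydrogen peroxide, OO
Why: asymmetric hydroboration–oxidation, in which boron adds to C3 (β to O1, the less substituted alkene carbon) and hydrogen to C2 from the same face so that 2-aryl and 3-OH must be trans, the face being chosen by the chiral Ipc group as for 1-arylcycloalkenes to give (2R,3S), and oxidation of the C–B bond proceeding with retention.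

**Step 6**
Reactants: 8 7-(benzyloxy)-2-[3,4-bis(benzyloxy)phenyl]-4H-chromene
Product: 12 (2S,3R)-7-(benzyloxy)-2-[3,4-bis(benzyloxy)phenyl]chroman-3-ol, via alkylborane 11 (not isolated)
Conditions: IpcBH2 [from (−)-α-pinene], Et2O/THF, −25 °C; then NaOH, H2O2, 0 °C to rt
Reagents that add atoms: hydrogen peroxide, OO
Why: the same syn-selective asymmetric hydroboration–oxidation with the antipodal reagent, which should deliver the enantiomeric 2,3-trans alcohol and so fix the (2S) centre of the upper unit.

**Step 7**
Reactants: 12 (2S,3R)-7-(benzyloxy)-2-[3,4-bis(benzyloxy)phenyl]chroman-3-ol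
Product: 13 (2S)-7-(benzyloxy)-2-[3,4-bis(benzyloxy)phenyl]chroman-3-one
Conditions: Dess–Martin periodinane, CH2Cl2, 0 °C to rt
Reagents that add atoms: none
Why: Dess–Martin oxidation of the secondary alcohol under near-neutral conditions, which should leave the enolisable C2 centre intact if the ketone is used at once.

**Step 8**
Reactants: 13 (2S)-7-(benzyloxy)-2-[3,4-bis(benzyloxy)phenyl]chroman-3-one
Product: 14 (2S,3S)-7-(benzyloxy)-2-[3,4-bis(benzyloxy)phenyl]chroman-3-ol
Conditions: LiBH(s-Bu)3 (L-Selectride), LiBr, THF, −78 °C; aqueous work-up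
Reagents that add atoms: none
Why: substrate-controlled ketone reduction in which the bulky hydride attacks C3 from the face opposite the 2-aryl group, so the new 3-OH is cis to ring B (3S), as established for flavan-3-ones.

**Step 9**
Reactants: 14 (2S,3S)-7-(benzyloxy)-2-[3,4-bis(benzyloxy)phenyl]chroman-3-ol
Product: 15 (2S,3S,4R)-7-(benzyloxy)-2-[3,4-bis(benzyloxy)phenyl]-4-(2-ethoxyethoxy)chroman-3-ol
Conditions: DDQ, 2-ethoxyethanol, CH2Cl2, rt
Reagents that add atoms: 2-ethoxyethanol, CCOCCO
Why: oxidative benzylic C–H functionalisation in which DDQ abstracts hydride from C4, whose cation is stabilised by O1 (ortho) and 7-OBn (para) on ring A, and the alcohol traps it trans to the 3-OH; the C4 configuration is of no consequence because it is ionised again in step 10.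

**Step 10**
Reactants: 15 (2S,3S,4R)-7-(benzyloxy)-2-[3,4-bis(benzyloxy)phenyl]-4-(2-ethoxyethoxy)chroman-3-ol; 10 (2R,3S)-7-(benzyloxy)-2-[3,4-bis(benzyloxy)phenyl]chroman-3-ol (3 equiv)
Product: 17 7,3',4'-tri-O-benzyl-ent-epifisetinidol-(4α→6)-7,3',4'-tri-O-benzylfisetinidol, via benzylic cation 16 (not isolated)
Conditions: Me3SiOTf (0.3 equiv), CH2Cl2, −78 to −40 °C; Et3N quench
Reagents that add atoms: none
Why: SN1 Friedel–Crafts alkylation in which the Lewis acid ionises the 4-alkoxy group and ring A of 10 attacks at C6 (para to O1, ortho to OBn, less hindered than C8) anti to the axial 3-OH of the 2,3-cis cation, so the new C4 centre is 3,4-trans (4α), while the excess of 10 holds back oligomerisation.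

**Step 11**
Reactants: 17 7,3',4'-tri-O-benzyl-ent-epifisetinidol-(4α→6)-7,3',4'-tri-O-benzylfisetinidol
Product: 18 ent-epifisetinidol-(4α→6)-fisetinidol
Conditions: H2 (1 atm), Pd(OH)2/C, THF/MeOH/H2O, rt
Reagents that add atoms: none
Why: catalytic hydrogenolysis of the six aryl benzyl ethers under neutral conditions, which should leave the benzylic C4–C6 interflavan bond, the ring C ether bonds and all five stereocentres untouched.

**Compound list**

1 | 3-(benzyloxy)phenol | Oc1cccc(OCc2ccccc2)c1 | starting material
2 | allyl bromide | C=CCBr | starting material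
3 | 1-(allyloxy)-3-(benzyloxy)benzene | C=CCOc1cccc(OCc2ccccc2)c1 | intermediate
4 | 2-allyl-5-(benzyloxy)phenol | C=CCc1ccc(OCc2ccccc2)cc1O | intermediate
5 | 3,4-bis(benzyloxy)benzoic acid | OC(=O)c1ccc(OCc2ccccc2)c(OCc2ccccc2)c1 | starting material
6 | 2-allyl-5-(benzyloxy)phenyl 3,4-bis(benzyloxy)benzoate | C=CCc1ccc(OCc2ccccc2)cc1OC(=O)c1ccc(OCc2ccccc2)c(OCc2ccccc2)c1 | intermediate
7 | 2-allyl-5-(benzyloxy)phenyl 1-[3,4-bis(benzyloxy)phenyl]vinyl ether (acyclic enol ether, not isolated) | C=CCc1ccc(OCc2ccccc2)cc1OC(=C)c1ccc(OCc2ccccc2)c(OCc2ccccc2)c1 | intermediate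
8 | 7-(benzyloxy)-2-[3,4-bis(benzyloxy)phenyl]-4H-chromene | C1(c2ccc(OCc3ccccc3)c(OCc3ccccc3)c2)=CCc2ccc(OCc3ccccc3)cc2O1 | intermediate
9 | [(2S,3S)-7-(benzyloxy)-2-[3,4-bis(benzyloxy)phenyl]chroman-3-yl](isopinocampheyl)borane, Ipc from (+)-α-pinene (not isolated) | C[C@H]1[C@H](B[C@H]5Cc6ccc(OCc7ccccc7)cc6O[C@@H]5c5ccc(OCc6ccccc6)c(OCc6ccccc6)c5)C[C@@H]2C[C@H]1C2(C)C | intermediate
10 | (2R,3S)-7-(benzyloxy)-2-[3,4-bis(benzyloxy)phenyl]chroman-3-ol (tri-O-benzylfisetinidol, 2,3-trans) | O[C@H]1Cc2ccc(OCc3ccccc3)cc2O[C@@H]1c1ccc(OCc3ccccc3)c(OCc3ccccc3)c1 | intermediate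
11 | [(2R,3R)-7-(benzyloxy)-2-[3,4-bis(benzyloxy)phenyl]chroman-3-yl](isopinocampheyl)borane, Ipc from (−)-α-pinene (not isolated) | C[C@@H]1[C@@H](B[C@@H]5Cc6ccc(OCc7ccccc7)cc6O[C@H]5c5ccc(OCc6ccccc6)c(OCc6ccccc6)c5)C[C@H]2C[C@@H]1C2(C)C | intermediate
12 | (2S,3R)-7-(benzyloxy)-2-[3,4-bis(benzyloxy)phenyl]chroman-3-ol (tri-O-benzyl-ent-fisetinidol, 2,3-trans) | O[C@@H]1Cc2ccc(OCc3ccccc3)cc2O[C@H]1c1ccc(OCc3ccccc3)c(OCc3ccccc3)c1 | intermediate
13 | (2S)-7-(benzyloxy)-2-[3,4-bis(benzyloxy)phenyl]chroman-3-one | O=C1Cc2ccc(OCc3ccccc3)cc2O[C@H]1c1ccc(OCc3ccccc3)c(OCc3ccccc3)c1 | intermediate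
14 | (2S,3S)-7-(benzyloxy)-2-[3,4-bis(benzyloxy)phenyl]chroman-3-ol (tri-O-benzyl-ent-epifisetinidol, 2,3-cis) | O[C@H]1Cc2ccc(OCc3ccccc3)cc2O[C@H]1c1ccc(OCc3ccccc3)c(OCc3ccccc3)c1 | intermediate
15 | (2S,3S,4R)-7-(benzyloxy)-2-[3,4-bis(benzyloxy)phenyl]-4-(2-ethoxyethoxy)chroman-3-ol (2,3-cis-3,4-trans) | O[C@H]1[C@H](OCCOCC)c2ccc(OCc3ccccc3)cc2O[C@H]1c1ccc(OCc3ccccc3)c(OCc3ccccc3)c1 | intermediate
16 | (2S,3S)-7-(benzyloxy)-2-[3,4-bis(benzyloxy)phenyl]-3-hydroxychroman-4-ylium (benzylic cation, not isolated) | O[C@H]1[CH+]c2ccc(OCc3ccccc3)cc2O[C@H]1c1ccc(OCc3ccccc3)c(OCc3ccccc3)c1 | intermediate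
17 | 7,3',4'-tri-O-benzyl-ent-epifisetinidol-(4α→6)-7,3',4'-tri-O-benzylfisetinidol (hexa-O-benzyl ether of 18 at the six phenolic oxygens, both 3-OH free; upper unit 2,3-cis-3,4-trans, lower unit 2,3-trans, same spatial arrangement at all five centres as 18) | C(Oc1ccc2c(c1)O[C@@H](c1ccc(OCc3ccccc3)c(OCc3ccccc3)c1)[C@@H](O)[C@@H]2c1cc2c(cc1OCc1ccccc1)O[C@H](c1ccc(OCc3ccccc3)c(OCc3ccccc3)c1)[C@@H](O)C2)c1ccccc1 | intermediate
18 | (2S,3S,4R)-2-(3,4-dihydroxyphenyl)-4-[(2R,3S)-2-(3,4-dihydroxyphenyl)-3,7-dihydroxychroman-6-yl]chroman-3,7-diol, ent-epifisetinidol-(4α→6)-fisetinidol | Oc1ccc2c(c1)O[C@@H](c1ccc(O)c(O)c1)[C@@H](O)[C@@H]2c1cc2c(cc1O)O[C@H](c1ccc(O)c(O)c1)[C@@H](O)C2 | target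

**Step count and risks**

Total step count: 11. Longest linear sequence: 10 (steps 1, 2, 3, 4, 6, 7, 8, 9, 10, 11); step 5 is the branch that supplies the lower unit.

Most likely to fail, first: step 4. The cascade may stop after carbonyl methylenation, or the titanium and aluminium species may shift the allyl double bond into conjugation before ring closure. The fallback sets out from 6 and comes back at 8. The ester is methylenated with one equivalent of the Tebbe reagent at 0 °C and the acyclic enol ether 7 is isolated on basic alumina. Ring C is then closed in a separate operation by ruthenium-carbene ring-closing metathesis with the second-generation Grubbs catalyst (H2IMes)(PCy3)Cl2Ru=CHPh in toluene at 70 °C, with 1,4-benzoquinone added against olefin migration. This moves the C2=C3 bond formation from the titanium cascade to a neutral ruthenium catalyst acting on a purified diene; new compound: none F0.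

Second: step 5 (step 6 shares the risk). Facial discrimination by the reagent on this enol ether may be insufficient, or the C3 borane may undergo β-elimination with opening of ring C. The fallback sets out from 8 and comes back at 10 and 12, replacing reagent control by resolution. Hydroboration–oxidation with BH3·THF should give the racemic 2,3-trans alcohol, an equimolar mixture of 10 and 12. Esterification with (S)-2-methoxy-2-phenylacetic acid (DCC, DMAP) gives the diastereomeric esters (2R,3S)-7-(benzyloxy)-2-[3,4-bis(benzyloxy)phenyl]chroman-3-yl (S)-2-methoxy-2-phenylacetate F1 and (2S,3R)-7-(benzyloxy)-2-[3,4-bis(benzyloxy)phenyl]chroman-3-yl (S)-2-methoxy-2-phenylacetate F2. These are separated by chromatography or crystallisation and each is saponified with LiOH in THF/H2O, to 10 and 12 respectively. Because the route consumes both antipodes, neither half of the racemate is wasted.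

Third: step 10. Alkylation may occur at C8 instead of C6 of the nucleophile, and the product or 15 itself may be alkylated further, since the benzylated ring A of the electrophile is as nucleophilic as that of 10. The fallback sets out from 10 and 15 and comes back at 18, replacing the protected nucleophile by the free phenol. Hydrogenolysis of 10 (H2, Pd(OH)2/C) gives (−)-fisetinidol F3. Its free 7-OH ring A is far more nucleophilic than any benzylated ring and is known as a reaction type to be alkylated at C6 by flavan C4 cations. Condensation of F3 with 15 (BF3·OEt2, THF/CH2Cl2, 0 °C) should give 7,3',4'-tri-O-benzyl-ent-epifisetinidol-(4α→6)-fisetinidol F4, and hydrogenolysis of its three benzyl ethers gives 18.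

**Further compounds**

F0 | step 4 | none | none
F1 | step 5 | (2R,3S)-7-(benzyloxy)-2-[3,4-bis(benzyloxy)phenyl]chroman-3-yl (S)-2-methoxy-2-phenylacetate | CO[C@H](C(=O)O[C@H]1Cc2ccc(OCc3ccccc3)cc2O[C@@H]1c1ccc(OCc3ccccc3)c(OCc3ccccc3)c1)c1ccccc1
F2 | step 5 | (2S,3R)-7-(benzyloxy)-2-[3,4-bis(benzyloxy)phenyl]chroman-3-yl (S)-2-methoxy-2-phenylacetate | CO[C@H](C(=O)O[C@@H]1Cc2ccc(OCc3ccccc3)cc2O[C@H]1c1ccc(OCc3ccccc3)c(OCc3ccccc3)c1)c1ccccc1
F3 | step 10 | (−)-fisetinidol, (2R,3S)-2-(3,4-dihydroxyphenyl)chroman-3,7-diol | O[C@H]1Cc2ccc(O)cc2O[C@@H]1c1ccc(O)c(O)c1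
F4 | step 10 | 7,3',4'-tri-O-benzyl-ent-epifisetinidol-(4α→6)-fisetinidol (18 carrying benzyl ethers on the three phenolic oxygens of the upper unit only) | C(Oc1ccc2c(c1)O[C@@H](c1ccc(OCc3ccccc3)c(OCc3ccccc3)c1)[C@@H](O)[C@@H]2c1cc2c(cc1O)O[C@H](c1ccc(O)c(O)c1)[C@@H](O)C2)c1ccccc1
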